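**Retrosynthetic overview**
1. Target 24 is cut at the C4–C5 C(sp3)–C(sp) bond of the acyl chain: redox-active glutarate half-ester 23 of alcohol 13 plus terminal 1,3-diyne 19 (new photo-copper decarboxylative diynylation, last step). The ester C–O bond comes from opening glutaric anhydride with 13.
2. Alcohol 13 is cut at the diyne C(sp)–C(sp) bond (Cadiot–Chodkiewicz): bromoalkyne 12 (propargyl alcohol + 1-bromododecane, alkyne zipper, bromination) plus 2-(hex-5-ynyl)furan 6.
3. Diyne 19 is cut at a C(sp3)–C(sp) bond: the C4 linchpin lithium (trimethylsilyl)butadiynide is alkylated with 2-(11-bromoundecyl)furan 15, then desilylated.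
4. Both furan–alkyl bonds come from one batch of 2-furyllithium 2, split between two α,ω-dihaloalkanes. No ring is built in the route (both furan rings are bought as furan), so there is no ring-forming order.

Assumption: the target has no stereocentre and no stereogenic double bond, so "single enantiomer" is taken to mean the one achiral structure written by the SMILES.

**Route**

Step 1
Reactants: 1 furan
Product: 2 2-furyllithium
Conditions: n-BuLi (1.0 equiv), 1 (1.3 equiv), THF, −78 → 0 °C, 1 h; kept at 0 °C under Ar as a titrated ca. 0.5 M solution and used the same day in two portions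
Reagents that add atoms: n-butyllithium (n-BuLi), [Li]CCCC
Why: Kinetic α-deprotonation of furan at C2 by n-BuLi in THF (heteroatom-directed lithiation) gives one batch of the C-nucleophile that serves both furan–alkyl bond formations.

Step 2
Reactants: 2 2-furyllithium; 3 1-bromo-4-chlorobutane
Product: 4 2-(4-chlorobutyl)furan
Conditions: 2 (THF solution, 1.0 equiv), 3 (1.1 equiv), THF, −78 °C → rt, 12 h
Reagents that add atoms: none
Why: SN2 alkylation in which 2-furyllithium displaces bromide far faster than chloride, so the chloride survives as the handle for step 3.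

Step 3
Reactants: 4 2-(4-chlorobutyl)furan; 5 lithium acetylide–ethylenediamine complex (LiC≡CH·H2NCH2CH2NH2)
Product: 6 2-(hex-5-yn-1-yl)furan
Conditions: 5 (1.5 equiv), NaI (10 mol %), DMSO, rt, 12 h
Reagents that add atoms: none
Why: SN2 acetylide alkylation by the primary chloride in DMSO with iodide catalysis; the 2-alkylfuran is inert to the base.

Step 4
Reactants: 7 prop-2-yn-1-ol; 8 1-bromododecane
Product: 10 pentadec-2-yn-1-ol, via dilithium 3-oxidoprop-1-yn-1-ide 9 (not isolated)
Conditions: n-BuLi (2.1 equiv), THF–HMPA, −78 → 0 °C; then 8, 0 °C → rt; then H2O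
Reagents that add atoms: none
Why: Alkylation of the propargyl alcohol C,O-dianion, whose acetylide carbon is far more nucleophilic than the lithium alkoxide, so SN2 C-alkylation gives the 2-alkyn-1-ol.

Step 5
Reactants: 10 pentadec-2-yn-1-ol
Product: 11 pentadec-14-yn-1-ol
Conditions: KH (4.5 equiv), H2N(CH2)3NH2, rt, 1 h; then 10, 0 °C → rt, 4 h; then H2O, 0 °C
Reagents that add atoms: none
Why: Alkyne zipper reaction, in which potassium 3-aminopropylamide moves the triple bond along the unbranched chain through propargyl–allenyl anion equilibria until it is trapped irreversibly as the terminal potassium acetylide.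

Step 6
Reactants: 11 pentadec-14-yn-1-ol
Product: 12 15-bromopentadec-14-yn-1-ol
Conditions: NBS (1.1 equiv), AgNO3 (10 mol %), acetone, rt, dark, 2 h
Reagents that add atoms: N-bromosuccinimide (NBS), O=C1CCC(=O)N1Br
Why: AgNO3-catalysed electrophilic bromination of the terminal alkyne through a silver acetylide, done on the furan-free partner because NBS would attack a furan ring.

Step 7
Reactants: 12 15-bromopentadec-14-yn-1-ol; 6 2-(hex-5-yn-1-yl)furan
Product: 13 21-(furan-2-yl)henicosa-14,16-diyn-1-ol
Conditions: CuCl (10 mol %), NH2OH·HCl (30 mol %), n-BuNH2 (30 % aq.), MeOH–THF, 0 °C; slow addition of 12 to 6 (1.3 equiv); 0 °C → rt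
Reagents that add atoms: none
Why: Cadiot–Chodkiewicz coupling, in which the copper acetylide of 6 couples with bromoalkyne 12 to form the unsymmetrical C(sp)–C(sp) bond while hydroxylamine keeps copper monovalent and suppresses Glaser homocoupling; the free OH and the furan are tolerated.

Step 8
Reactants: 2 2-furyllithium; 14 1,11-dibromoundecane
Product: 15 2-(11-bromoundecyl)furan
Conditions: 2 (THF solution, 1.0 equiv) cannulated into 14 (3 equiv), THF, −78 °C → rt, 12 h
Reagents that add atoms: none
Why: SN2 alkylation of 2-furyllithium, where a threefold excess of the symmetrical dibromide and inverse addition give the mono-substitution product and unchanged 14 is recovered.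

Step 9
Reactants: 16 1,4-bis(trimethylsilyl)buta-1,3-diyne; 15 2-(11-bromoundecyl)furan
Product: 18 2-[15-(trimethylsilyl)pentadeca-12,14-diyn-1-yl]furan, via lithium (trimethylsilyl)buta-1,3-diyn-1-ide 17 (not isolated)
Conditions: 16 (1.4 equiv), MeLi·LiBr (1.3 equiv), THF, 0 °C → rt, 3 h; then 15, HMPA, −78 °C → rt, 16 h
Reagents that add atoms: none
Why: MeLi cleaves one alkynyl C–Si bond of 16 (mono-desilylation, giving Me4Si) and the resulting lithium diynylide undergoes SN2 acetylide alkylation with the primary bromide in THF–HMPA; this weakly basic anion does not metalate the furan.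

Step 10
Reactants: 18 2-[15-(trimethylsilyl)pentadeca-12,14-diyn-1-yl]furan
Product: 19 2-(pentadeca-12,14-diyn-1-yl)furan
Conditions: K2CO3 (0.3 equiv), MeOH–THF, 0 °C → rt, 1 h; silica plug; stored cold and dark as a solution
Reagents that add atoms: none
Why: Base-catalysed protodesilylation (methanolysis) of the alkynyl C–Si bond; no other group in 18 is base-labile.

Step 11
Reactants: 13 21-(furan-2-yl)henicosa-14,16-diyn-1-ol; 20 glutaric anhydride
Product: 21 5-{[21-(furan-2-yl)henicosa-14,16-diyn-1-yl]oxy}-5-oxopentanoic acid
Conditions: 20 (1.5 equiv), DMAP (10 mol %), Et3N (1.5 equiv), CH2Cl2, rt; wash with aq. citric acid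
Reagents that add atoms: none
Why: DMAP-catalysed ring-opening acylation of the primary alcohol by the cyclic anhydride (nucleophilic acyl substitution) forms the ester C–O bond of the target and leaves one free carboxyl group, with no possibility of double acylation.

Step 12
Reactants: 21 5-{[21-(furan-2-yl)henicosa-14,16-diyn-1-yl]oxy}-5-oxopentanoic acid; 22 N-hydroxyphthalimide
Product: 23 1-(1,3-dioxoisoindolin-2-yl) 5-[21-(furan-2-yl)henicosa-14,16-diyn-1-yl] pentanedioate
Conditions: 22 (1.1 equiv), DIC (1.1 equiv), DMAP (5 mol %), CH2Cl2, 0 °C → rt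
Reagents that add atoms: none
Why: Carbodiimide (Steglich-type) esterification of the free acid with N-hydroxyphthalimide gives the redox-active ester; the alkyl ester, the diyne and the furan are untouched.

Step 13
Reactants: 23 1-(1,3-dioxoisoindolin-2-yl) 5-[21-(furan-2-yl)henicosa-14,16-diyn-1-yl] pentanedioate; 19 2-(pentadeca-12,14-diyn-1-yl)furan
Product: 24 21-(furan-2-yl)henicosa-14,16-diyn-1-yl 19-(furan-2-yl)nonadeca-5,7-diynoate (target)
Conditions: Cu(MeCN)4PF6 (10 mol %), 4,4′,4″-tri-tert-butyl-2,2′:6′,2″-terpyridine (12 mol %), Et3N (2 equiv), 19 (1.5 equiv), degassed THF–MeCN (1:1), blue LEDs (450 nm), 20 °C, 16 h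
Reagents that add atoms: none
Why: Proposed new method: a photoinduced copper-catalysed decarboxylative C(sp3)–C(sp) coupling of a primary alkyl N-acyloxyphthalimide with a terminal conjugated 1,3-diyne, in which amine-assisted cupration of 19 gives a terpyridine-ligated monovalent copper butadiynylide whose extended π-system absorbs blue light, its excited state transfers one electron to 23, the radical anion fragments to phthalimide anion, CO2 and the primary 3-(alkoxycarbonyl)propyl radical, this radical is captured by the divalent copper diynylide formed in the same event, and reductive elimination from trivalent copper forges the C4–C5 bond and returns monovalent copper, while the tridentate ligand keeps the diynylide monomeric and disfavours Glaser dimerisation and the internal diyne and furan of 23 have no acidic C–H to engage copper; the closest known reaction type is the photoinduced copper-catalysed decarboxylative alkynylation of redox-active esters with simple terminal alkynes (a radical Sonogashira-type coupling), which has not been shown with a terminal 1,3-diyne to make an unsymmetrical dialkyl diyne without a haloalkyne.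

**Compound list**
1 | furan | c1ccoc1 | starting material
2 | 2-furyllithium | [Li]c1ccco1 | intermediate
3 | 1-bromo-4-chlorobutane | ClCCCCBr | starting material
4 | 2-(4-chlorobutyl)furan | ClCCCCc1ccco1 | intermediate
5 | lithium acetylide–ethylenediamine complex (LiC≡CH·H2NCH2CH2NH2) | [Li+].[C-]#C.NCCN | starting material
6 | 2-(hex-5-yn-1-yl)furan | C#CCCCCc1ccco1 | intermediate
7 | prop-2-yn-1-ol | OCC#C | starting material
8 | 1-bromododecane | CCCCCCCCCCCCBr | starting material
9 | dilithium 3-oxidoprop-1-yn-1-ide | [Li+].[Li+].[O-]CC#[C-] | intermediate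
10 | pentadec-2-yn-1-ol | CCCCCCCCCCCCC#CCO | intermediate
11 | pentadec-14-yn-1-ol | C#CCCCCCCCCCCCCCO | intermediate
12 | 15-bromopentadec-14-yn-1-ol | BrC#CCCCCCCCCCCCCCO | intermediate
13 | 21-(furan-2-yl)henicosa-14,16-diyn-1-ol | OCCCCCCCCCCCCCC#CC#CCCCCc1ccco1 | intermediate
14 | 1,11-dibromoundecane | BrCCCCCCCCCCCBr | starting material
15 | 2-(11-bromoundecyl)furan | BrCCCCCCCCCCCc1ccco1 | intermediate
16 | 1,4-bis(trimethylsilyl)buta-1,3-diyne | C[Si](C)(C)C#CC#C[Si](C)(C)C | starting material
17 | lithium (trimethylsilyl)buta-1,3-diyn-1-ide | [Li+].[C-]#CC#C[Si](C)(C)C | intermediate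
18 | 2-[15-(trimethylsilyl)pentadeca-12,14-diyn-1-yl]furan | C[Si](C)(C)C#CC#CCCCCCCCCCCCc1ccco1 | intermediate
19 | 2-(pentadeca-12,14-diyn-1-yl)furan | C#CC#CCCCCCCCCCCCc1ccco1 | intermediate
20 | glutaric anhydride (oxane-2,6-dione) | O=C1CCCC(=O)O1 | starting material
21 | 5-{[21-(furan-2-yl)henicosa-14,16-diyn-1-yl]oxy}-5-oxopentanoic acid | OC(=O)CCCC(=O)OCCCCCCCCCCCCCC#CC#CCCCCc1ccco1 | intermediate
22 | N-hydroxyphthalimide | ON1C(=O)c2ccccc2C1=O | starting material
23 | 1-(1,3-dioxoisoindolin-2-yl) 5-[21-(furan-2-yl)henicosa-14,16-diyn-1-yl] pentanedioate | O=C(CCCC(=O)ON1C(=O)c2ccccc2C1=O)OCCCCCCCCCCCCCC#CC#CCCCCc1ccco1 | intermediate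
24 | 21-(furan-2-yl)henicosa-14,16-diyn-1-yl 19-(furan-2-yl)nonadeca-5,7-diynoate | O=C(CCCC#CC#CCCCCCCCCCCCc1ccco1)OCCCCCCCCCCCCCC#CC#CCCCCc1ccco1 | target

**Totals**
Total step count: 13.
Longest linear sequence: 7 steps (steps 4, 5, 6, 7, 11, 12, 13, from prop-2-yn-1-ol and 1-bromododecane; the branch through steps 1, 2, 3, 7, 11, 12, 13 from furan is equally long).

**Three steps most likely to fail**

Step 13 (the proposed new step). The risks are Glaser-type dimerisation of 19 to a tetrayne, hydrodecarboxylation of 23, and poor photoactivity or low stability of the copper diynylide. The fallback uses only known chemistry; it sets out from 15 and 13 and comes back to the route at 24. Bromide 15 is treated with 5 in DMSO at rt to give 2-(tridec-12-yn-1-yl)furan F1. Bought hex-5-ynoic acid (OC(=O)CCCC#C) is brominated with NBS and catalytic AgNO3 in acetone to 6-bromohex-5-ynoic acid F2. Cadiot–Chodkiewicz coupling of F1 with F2 (CuCl, NH2OH·HCl, aq. n-BuNH2, MeOH, 0 °C) gives 19-(furan-2-yl)nonadeca-5,7-diynoic acid F3. Steglich esterification of F3 with 13 (EDC·HCl, DMAP, CH2Cl2, rt) gives 24. This replaces the radical C(sp3)–C(sp) coupling by a C(sp)–C(sp) coupling and a classical ester condensation.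

Step 7 (Cadiot–Chodkiewicz coupling of two aliphatic partners). The risk is homocoupling of either alkyne and a difficult separation of three diynes of similar polarity. The fallback sets out from 11 and 4 and comes back at 13; it replaces the C(sp)–C(sp) coupling by a chloroenyne elimination and a C(sp3)–C(sp) alkylation. Alkyne 11 is coupled under Sonogashira conditions (Pd(PPh3)4, CuI, n-BuNH2, Et2O, rt) with an excess of (Z)-1,2-dichloroethene (Cl/C=C\Cl) to give (Z)-17-chloroheptadec-16-en-14-yn-1-ol F4. Chloride 4 is converted with NaI in acetone at reflux (Finkelstein exchange) into 2-(4-iodobutyl)furan F5. F4 is treated with LiN(i-Pr)2 (3.3 equiv, THF, −78 → 0 °C), which deprotonates the hydroxyl, eliminates HCl anti and deprotonates the new terminal diyne to give dilithium 17-oxidoheptadeca-1,3-diyn-1-ide F6. F6 is alkylated at carbon with F5 in THF–HMPA (−78 °C → rt) and gives 13 after aqueous work-up.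

Step 9 (mono-desilylation and alkylation of the C4 linchpin). The risks are incomplete or double Si–C cleavage of 16 and sluggish alkylation of the silyl-capped diynylide by the long-chain bromide. The fallback sets out from 15 and comes back at 19, bypassing 18 and step 10; it uses a silicon-free C4 source that delivers the terminal diyne directly. Bought 1,4-dichlorobut-2-yne (ClCC#CCCl) is treated with NaNH2 (3 equiv) in liquid NH3 at −33 °C, where double dehydrochlorination and deprotonation give sodium buta-1,3-diyn-1-ide F7. F7 is alkylated with 15 (THF co-solvent, −33 °C → rt) to give 19.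

**Further compounds**
F1 | step 13 | 2-(tridec-12-yn-1-yl)furan | C#CCCCCCCCCCCCc1ccco1
F2 | step 13 | 6-bromohex-5-ynoic acid | OC(=O)CCCC#CBr
F3 | step 13 | 19-(furan-2-yl)nonadeca-5,7-diynoic acid | OC(=O)CCCC#CC#CCCCCCCCCCCCc1ccco1
F4 | step 7 | (Z)-17-chloroheptadec-16-en-14-yn-1-ol | OCCCCCCCCCCCCCC#C/C=C\Cl
F5 | step 7 | 2-(4-iodobutyl)furan | ICCCCc1ccco1
F6 | step 7 | dilithium 17-oxidoheptadeca-1,3-diyn-1-ide | [Li+].[Li+].[O-]CCCCCCCCCCCCCC#CC#[C-]
F7 | step 9 | sodium buta-1,3-diyn-1-ide | [Na+].[C-]#CC#C
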